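The earlier runs and the new flask stem from a simulated flask from invented constants; the scatter is artificial.

Start with the readings.

| flask | substrate | remark | time |
|---|---|---|---|
| north-east | 10 mM | run made earlier |  |
| south-east | 5 mM | run made earlier |  |
| north | 7.5 mM | run made earlier |  |
| eta | 10 mM | a closed flask charged with all of it at once and left for 8.0 min | 8.0 min |
| beta | 10 mM | one stirred flow tank at steady state, fed with the mixture as stated, mean residence time 8.0 min |  |

| run | time / min | target / % |
|---|---|---|
| north-east | 1.00 | 2.2 |
| north-east | 3.00 | 13.5 |
| north-east | 5.00 | 25.3 |
| north-east | 8.00 | 34.4 |
| south-east | 1.50 | 6.2 |
| south-east | 3.00 | 15.8 |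
| south-east | 5.00 | 28.0 |
| south-east | 6.00 | 31.3 |
| north | 0.833 | 2.0 |
| north | 2.50 | 14.3 |
| north | 4.00 | 21.2 |
| north | 6.00 | 29.5 |

(scatter of a reading: 1 percentage point)

- the stated concentrations are those of everything mixed, before any reaction; amounts are the same in each set-up
- the earlier runs were made in a closed, stirred flask
- a reading or a percentage of target counts all its forms, free or not

- the set-up with the highest amount of target at the outlet or at the end, in percent of the substrate put in ("none" if the first two lie within 2 percentage points) (eta / beta / none)
- amount of target at the outlet or at the end, in percent of the substrate put in, eta
- amount of target at the outlet or at the end, in percent of the substrate put in, beta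

At 5.00 min, the run from 10 mM shows 25.3% and the run from 5 mM shows 28.0%. That gap of 2.7 percentage points lies between two readings that each scatter by 1 point, so it is no firm difference, and I take, as a working choice, one curve of percent against age for these charges. Flask eta has the charge of the north-east run and stands for the same time, so I expect it to repeat that run, which read 34.4% at 8.00 min.

What does tank beta hold? Its outlet mixes ages, and for a mean residence time τ the fraction older than age t is exp(−t/τ), the residence-time distribution. Call the fraction older than eta's time the old share, 36.8%. With that one curve I treat each age in the outlet as a small closed flask, and averaging the north-east readings over the younger ages then adds 10.1% of the substrate.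

Can beta catch eta? Coming within 2 points needs the old share to average 60.7%, yet the curve gained 12 points over 2.00 min, then 9.1 points over the next 3.00 min. My reckoning therefore favours eta, with beta at 22.8% if the old share merely held the last reading.

The forecast gives eta, with eta at 35% and beta at 24.5% (20% to 29%): “Back-mixing penalises a two-step sequence with a lag”.

The result is eta, with eta at 35.6% and beta at 25.9%.

    substrate → intermediate A (k = 0.00380 /s)
    intermediate A → side product (k = 0.00440 /s)
    substrate ⇌ intermediate B (K = 3.60, k = 0.00650 /s)
    intermediate B ⇌ intermediate C (K = 3.40, k = 0.00170 /s)
    intermediate B → target (k = 0.00550 /s)
    intermediate B ⇌ intermediate D (K = 0.580, k = 0.0140 /s)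
    substrate + target ⇌ idle adduct, settled at all times (K = 50.0 /M)

On my reckoning of the younger ages, beta's figure makes the old share average 42.9%, which is less than the 60.7% required. Eta left until 80.0 min reaches 53.9%, also less than 60.7%. By its forward rate alone, with the way back not counted, substrate has a half-life of 1.8 min towards intermediate B, shorter than the 3.0 min towards intermediate A.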